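At early times whatever has formed is still target, and the isomer of the product can only grow out of it. So the share asked for is a contest between two times.

| flask | starting material | partner | protic impurity | temperature | time |
|---|---|---|---|---|---|
| ochre | 0.050 M | 1.20 equiv | 0.0250 M | 80 °C | 30 s |
| teal | 0.050 M | 1.20 equiv | 0.0250 M | 60 °C | 30 s |
| blue | 0.050 M | 1.20 equiv | 0.0250 M | 40 °C | 30 s |
| amber | 0.050 M | 1.20 equiv | 0.0250 M | 100 °C | 30 s |

    starting material + partner + released group → target + 2 released group (k1 = 49 /M²/s, Ea1 = 55.0 kJ/mol)
    starting material + protic impurity → quenched substrate (k2 = 33 /M/s, Ea2 = 40.0 kJ/mol)
    starting material + partner → target + released group (k3 = 0.10 /M/s, Ea3 = 85.0 kJ/mol)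
    target ⇌ isomer of the product (K4 = 1.8, k4 = 0.11 /s, Ea4 = 100 kJ/mol, ΔH4 = 3.00 kJ/mol)
    (constants at 100 °C)

- the constants hold at 100 °C; other temperatures follow from the activation energies and enthalpies

1. the flask with the highest share of target in all that became target or isomer of the product ("all alike" if they lie within 1.5 percentage points) (ochre / teal / blue / amber / all alike)
2. share of target in all that became target or isomer of the product, ochre
3. share of target in all that became target or isomer of the product, teal
4. share of target in all that became target or isomer of the product, blue
5. share of target in all that became target or isomer of the product, amber

The first time is the time given, t. The second is τ, the relaxation time of target and isomer of the product: the reciprocal of the forward and reverse constants added. This step is first order, so no concentration enters τ. For blue the relaxation half-life is 30.3 min, long against the time given, so t/τ comes to 0.0115. We carry this number, N, the exposure: time given over relaxation time. For amber the constants stand as given, so τ is 5.84 s, shorter than the time given, and N is 5.13.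

We assume that target is made at a steady rate, so that rate cancels from the share. Let φ be the isomer's fraction at equilibrium, K/(1+K), which is 0.643 at the given constants. Integrating the relaxation over the time of making gives the share S = 1 − φ(1 − (1 − e^(−N))/N). For small N this becomes S ≈ 1 − φN/2. Small N is kinetic control, and large N moves toward thermodynamic control. Our amber share is 48.2 %. Keeping that φ as a rough step, our blue share is 99.6 %.

The forecast named blue, with 81 % for ochre, 96.9 % for teal, 99.7 % for blue and 51 % for amber. Of target it held that “most of it is made late in the 30 s”, where we took steady making, and its amber figure stands above ours.

The simulation gives blue as highest, with 81.0 % for ochre, 96.6 % for teal, 99.6 % for blue and 51.3 % for amber.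

The largest single effect on the gap between amber and blue is what temperature does to the turning of target into isomer of the product. With that taken away, the gap of 48 percentage points shrinks to 0.077 points. In our terms, this is the exposure climbing from 0.0115 to 5.13.

Take a neighbour of blue with 0.030 M of starting material, which makes 0.833 equiv of protic impurity. Its temperature and time are those of blue and no concentration enters N, so N stays 0.0115 and S stays 99.6 %. The simulation gives 99.6 %.

All constants are assumed; the run is a simulation.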